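The data come from a simulation on assumed constants.

Given time, the one-way step to ring must win, so in this flask the open dimer is a resting state that fills and later drains, and its peak comes when it stands in balance with the free starting material.

- teal: starting material 0.80 M; the very flask that is asked about, followed so far
- flask: starting material 0.80 M; time 10 h

teal run (percent of the starting material charged)

| time / min | open dimer / % | ring / % |
|---|---|---|
| 40.0 | 19.8 | 11.1 |
| 50.0 | 19.1 | 12.1 |
| 60.0 | 21.5 | 14.2 |
| 80.0 | 25.5 | 19.7 |
| 90.0 | 25.7 | 20.6 |
| 120 | 27.2 | 21.6 |

(standard deviation of a reading: 1 percentage point)

* the best time, 10 h at the latest, for open dimer
* the amount of open dimer, in percent of the starting material charged, at that time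

In fractions of the charge, that balance means the dimer fraction divided by the square of the free fraction equals a dimer number which, at constant temperature, is proportional to the charge. The free fraction is not read, but we can bound it by the unread remainder, which is one minus dimer and ring. While the dimer still rises, the dimer fraction over the squared remainder is a floor on that number, and at 120 min of the teal run this floor reads 1.04. Tested at 80.0 min of the teal run, the same figure reads 0.849, so in these readings it is still climbing and one number gives a bound, not a time. The dimer readings of the teal run gained 1.7 percentage points over that span against a scatter of 1 point, so we expect the peak not far past the last reading. The forecast says 2.5 h and 28%, "followed by a slow decline".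

    starting material → ring (k = 6.15 × 10⁻⁵ /s)
    2 starting material ⇌ open dimer (K = 3.70 /M, k = 8.41 × 10⁻⁵ /M/s)
    ring → over-reaction product (k = 4.03 × 10⁻⁷ /s)
    starting material ⇌ dormant form (K = 1.76, k = 7.32 × 10⁻⁵ /s)

The flask peaks at 2.73 h with 27.0%, and free starting material then stands at 21.3%. Dimer over squared free is there 5.92, above the floor. The neighbour flask is charged with a quarter of this flask's starting material, at 0.20 M, so its floor drops to 0.259, and its best is 9.26%, a third of this flask's.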